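**Strategy.** The twofold-symmetric bis-chromanone is cut through both pyranone rings at O1–C2 and C4–C4a (and their primed twins). This leaves two phloroglucinol rings and a succinate core C4–C3–C3′–C4′ that carries both anisyl carbinol carbons, stored as an enantiopure bis-γ-lactone. In one flask two aryl-cerium additions open the lactones (C4–C4a), and acid then frees the ortho-phenols, which capture the p-methoxybenzylic cations (O1–C2) and close both rings. The step exploits the twofold axis through C3–C3′, the O1/C4a ambident phloroglucinol ring and the cation-stabilising 4′-OMe. C3/C3′ relay their configuration to C2/C2′; kinetic protonation finally resets C3/C3′ cis.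

Key step: step 6

Remark: flavanone numbering is used (O1, C2, C3, C4, C4a … C8a; primes for the second unit). The target is 2,3-cis in both pyranone rings (anisyl group and C3–C3′ bond on the same ring face); this is assumed to be the less stable arrangement and is therefore installed last under kinetic control.

Step 1
Reactants: 1 (S)-4-benzyl-1,3-oxazolidin-2-one; 2 3-(4-methoxyphenyl)propanoyl chloride
Product: 3 (S)-4-benzyl-3-[3-(4-methoxyphenyl)propanoyl]-1,3-oxazolidin-2-one
Conditions: n-BuLi, THF, −78 °C; then 2, −78 → 0 °C
Reagents that add atoms: none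
Why: N-acylation of the lithiated oxazolidinone by the acid chloride (imide formation) attaches the chiral auxiliary; no stereocenter is formed.

Step 2
Reactants: 3 (S)-4-benzyl-3-[3-(4-methoxyphenyl)propanoyl]-1,3-oxazolidin-2-one (two molecules)
Product: 4 (4S,4'S)-3,3'-[(2R,3R)-2,3-bis(4-methoxybenzyl)butanedioyl]bis(4-benzyl-1,3-oxazolidin-2-one)
Conditions: LiN(i-Pr)2, THF, −78 °C; then CuCl2, DMF, −78 → 0 °C
Reagents that add atoms: none
Why: Enolate oxidative homocoupling of the chelated Z-lithium enolate should form the C3–C3′ bond on the enolate face remote from the 4-benzyl group in both halves, so the two (S)-auxiliaries set both new centers R.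

Step 3
Reactants: 4 (4S,4'S)-3,3'-[(2R,3R)-2,3-bis(4-methoxybenzyl)butanedioyl]bis(4-benzyl-1,3-oxazolidin-2-one)
Product: 5 (2R,3R)-2,3-bis(4-methoxybenzyl)butanedioic acid
Conditions: LiOH, H2O2, THF/H2O, 0 °C; Na2SO3; then aqueous HCl
Reagents that add atoms: hydrogen peroxide (as LiOOH), OO
Why: Hydroperoxide attacks the exocyclic imide carbonyl selectively (auxiliary cleavage) and should release the diacid without enolising the α-stereocenters.

Step 4
Reactants: 5 (2R,3R)-2,3-bis(4-methoxybenzyl)butanedioic acid
Product: 6 (3S,3aS,6S,6aS)-3,6-bis(4-methoxyphenyl)tetrahydrofuro[3,4-c]furan-1,4-dione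
Conditions: DDQ (2.4 equiv), 1,4-dioxane, 80 °C
Reagents that add atoms: none
Why: Oxidative benzylic lactonization: DDQ abstracts hydride from each p-methoxybenzylic CH2 and the carboxyl group of the other half traps the cation in a 5-exo closure, the (R,R) core enforcing the cis ring fusion and allylic 1,3-strain placing both aryl groups exo.

Step 5
Reactants: 7 phloroglucinol
Product: 8 1,3,5-tris(methoxymethoxy)benzene
Conditions: MOMCl, i-Pr2NEt, CH2Cl2, 0 °C → rt
Reagents that add atoms: chloromethyl methyl ether (MOMCl), COCCl
Why: Threefold O-alkylation (acetal protection) masks the phenols and provides the directing groups for ortho-metalation; no stereocenter is formed.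

Step 6
Reactants: 6 (3S,3aS,6S,6aS)-3,6-bis(4-methoxyphenyl)tetrahydrofuro[3,4-c]furan-1,4-dione; 8 1,3,5-tris(methoxymethoxy)benzene (2.1 equiv)
Product: 12 (2R,2'R,3S,3'S)-5,5',7,7'-tetrahydroxy-2,2'-bis(4-methoxyphenyl)-[3,3'-bichromane]-4,4'-dione, via aryllithium 9 (not isolated), via arylcerium dichloride 10 (not isolated), via bis(hydroxy ketone) 11 (not isolated)
Conditions: 8, n-BuLi, THF, 0 °C; CeCl3, −78 °C; then 6, −78 → −40 °C; then HCl, MeOH, 0 → 45 °C
Reagents that add atoms: none
Why: Directed ortho-lithiation of 8 and transmetalation to the weakly basic aryl-cerium reagent 10 should allow one 1,2-addition to each lactone carbonyl of 6 (the known addition of aryl-metals to lactones to give lactols/γ-hydroxy ketones), which forms C4–C4a and C4′–C4a′ and leaves the anisyl carbons as carbinols in 11. Methanolic HCl then cleaves the six MOM acetals and ionises each p-methoxybenzylic carbinol, and the ortho-phenol of the neighbouring aroyl group traps the cation to form O1–C2 and O1′–C2′, the known acid cyclodehydration of 2′-hydroxy-β-hydroxydihydrochalcones to flavanones. Both pyranone rings close in the 6-exo-trig mode onto the quinone-methide-like cation (6-exo-tet if the protonated carbinol is displaced directly). C3 and C3′ come unchanged from the succinate core and control the new C2 and C2′ centers: allylic 1,3-strain holds H3 in the plane of the cation, so the phenol tethered through C4 adds to the face that sets the aryl group trans to the C3 substituent, and a backside displacement of the (S)-carbinol leads to the same (2R,3S) ring, which should also be the more stable one. The step needs C-acylation and O-benzylation instead of C-benzylation of the phloroglucinol ring, secured by using the arene as a carbanion first and forming the cation only when an ortho-OH sits six atoms away, and it needs C3 to survive, secured by the in-plane H3 being misaligned for proton loss and by a short, mild acid stage.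

Step 7
Reactants: 12 (2R,2'R,3S,3'S)-5,5',7,7'-tetrahydroxy-2,2'-bis(4-methoxyphenyl)-[3,3'-bichromane]-4,4'-dione
Product: 14 (2R,2'R,3R,3'R)-5,5',7,7'-tetrahydroxy-2,2'-bis(4-methoxyphenyl)-[3,3'-bichromane]-4,4'-dione, via hexakis(trimethylsilyl) bis(enol ether) 13 (not isolated)
Conditions: TMSOTf, Et3N, CH2Cl2, 0 °C → rt; solvent switch to THF; then pivalic acid, Bu4NF, −78 → −20 °C; neutral work-up
Reagents that add atoms: none
Why: Soft enolization converts both ketones into silyl enol ethers (and caps the phenols), which erases C3/C3′ but not C2/C2′; fluoride then releases each enolate next to a bulky acid, and kinetic protonation should occur on the C3 face opposite the pseudo-axial 2-aryl group, giving the 2,3-cis rings.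

**Compound list**

1 | (S)-4-benzyl-1,3-oxazolidin-2-one | O=C1N[C@@H](Cc2ccccc2)CO1 | starting material
2 | 3-(4-methoxyphenyl)propanoyl chloride | COc1ccc(CCC(=O)Cl)cc1 | starting material
3 | (S)-4-benzyl-3-[3-(4-methoxyphenyl)propanoyl]-1,3-oxazolidin-2-one | COc1ccc(CCC(=O)N2[C@@H](Cc3ccccc3)COC2=O)cc1 | intermediate
4 | (4S,4'S)-3,3'-[(2R,3R)-2,3-bis(4-methoxybenzyl)butanedioyl]bis(4-benzyl-1,3-oxazolidin-2-one) | COc1ccc(C[C@@H](C(=O)N2[C@@H](Cc3ccccc3)COC2=O)[C@@H](Cc2ccc(OC)cc2)C(=O)N2[C@@H](Cc3ccccc3)COC2=O)cc1 | intermediate
5 | (2R,3R)-2,3-bis(4-methoxybenzyl)butanedioic acid | COc1ccc(C[C@@H](C(=O)O)[C@@H](Cc2ccc(OC)cc2)C(=O)O)cc1 | intermediate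
6 | (3S,3aS,6S,6aS)-3,6-bis(4-methoxyphenyl)tetrahydrofuro[3,4-c]furan-1,4-dione (cis-fused, both aryl groups exo) | O=C1O[C@H](c2ccc(OC)cc2)[C@H]2C(=O)O[C@H](c3ccc(OC)cc3)[C@@H]12 | intermediate
7 | phloroglucinol (benzene-1,3,5-triol) | Oc1cc(O)cc(O)c1 | starting material
8 | 1,3,5-tris(methoxymethoxy)benzene | COCOc1cc(OCOC)cc(OCOC)c1 | intermediate
9 | 2,4,6-tris(methoxymethoxy)phenyllithium (formed in the flask) | COCOc1cc(OCOC)cc(OCOC)c1[Li] | intermediate
10 | dichloro[2,4,6-tris(methoxymethoxy)phenyl]cerium (formed in the flask) | COCOc1cc(OCOC)cc(OCOC)c1[Ce](Cl)Cl | intermediate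
11 | (2S,3S)-2,3-bis[(S)-hydroxy(4-methoxyphenyl)methyl]-1,4-bis[2,4,6-tris(methoxymethoxy)phenyl]butane-1,4-dione (formed in the flask; held as its bis-lactol alkoxide until the acid is added) | COCOc1cc(OCOC)cc(OCOC)c1C(=O)[C@H]([C@H](O)c1ccc(OC)cc1)[C@@H]([C@H](O)c1ccc(OC)cc1)C(=O)c1c(OCOC)cc(OCOC)cc1OCOC | intermediate
12 | (2R,2'R,3S,3'S)-5,5',7,7'-tetrahydroxy-2,2'-bis(4-methoxyphenyl)-[3,3'-bichromane]-4,4'-dione (2,3-trans in both rings) | COc1ccc([C@@H]2Oc3cc(O)cc(O)c3C(=O)[C@H]2[C@@H]2C(=O)c3c(O)cc(O)cc3O[C@H]2c2ccc(OC)cc2)cc1 | intermediate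
13 | (2S,2'S)-2,2'-bis(4-methoxyphenyl)-4,4',5,5',7,7'-hexakis(trimethylsilyloxy)-2H,2'H-3,3'-bichromene (formed in the flask; same spatial arrangement at C2 as in 12, the descriptor changes because C3 now outranks the aryl group) | COc1ccc([C@@H]2Oc3cc(O[Si](C)(C)C)cc(O[Si](C)(C)C)c3C(O[Si](C)(C)C)=C2C2=C(O[Si](C)(C)C)c3c(O[Si](C)(C)C)cc(O[Si](C)(C)C)cc3O[C@H]2c2ccc(OC)cc2)cc1 | intermediate
14 | (2R,2'R,3R,3'R)-5,5',7,7'-tetrahydroxy-2,2'-bis(4-methoxyphenyl)-[3,3'-bichromane]-4,4'-dione (2,3-cis in both rings) | COc1ccc([C@@H]2Oc3cc(O)cc(O)c3C(=O)[C@@H]2[C@H]2C(=O)c3c(O)cc(O)cc3O[C@H]2c2ccc(OC)cc2)cc1 | target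

**Step count.** Total: 7 steps. Longest linear sequence: 6 steps (1, 2, 3, 4, 6, 7); step 5 is a one-step side branch.

**Steps most likely to fail**

Step 6. The aryl-metal may act as a base on the lactone α-CH, after which the enolate expels the benzylic carboxylate and the bicycle unravels. In the acid stage the cation may lose H3 (chalcone formation) or benzylate a free phloroglucinol carbon, which would erode the C3 → C2 relay. The fallback sets out from 5 and 7 and comes back at 12, making the two bonds in separate operations. Diacid 5 and phloroglucinol 7 would be heated in BF3·OEt2 (Friedel–Crafts/Fries-type C-acylation of phloroglucinol by an alkanoic acid) to give (2R,3R)-2,3-bis(4-methoxybenzyl)-1,4-bis(2,4,6-trihydroxyphenyl)butane-1,4-dione F1. DDQ in dioxane at room temperature would then abstract hydride from each p-methoxybenzylic CH2 so that the ortho-phenol closes the ring (oxidative cyclization of a 2′-hydroxydihydrochalcone to a flavanone) under the same allylic-strain control, giving 12.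

Step 7. Double enolization may be incomplete, the protonation may discriminate poorly between the two faces, or the product may drift back to trans on work-up. The fallback sets out from 13 and comes back at 14, replacing protonation by syn addition of hydrogen. Bis(enol ether) 13 would be oxidised with DDQ (CH2Cl2, 0 °C; aqueous work-up removes the aryl silyl ethers) to the C3=C3′ ene-dione (E,2S,2'S)-5,5',7,7'-tetrahydroxy-2,2'-bis(4-methoxyphenyl)-[3,3'-bichromanylidene]-4,4'-dione F2 (oxidation of a 1,4-bis(silyloxy)diene to an ene-dione). H2 over Pd/C (palladium on carbon) in EtOAc should then add both hydrogens to the alkene face opposite the two pseudo-axial aryl groups, which the twofold axis places on one and the same face, giving 14.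

Step 4. DDQ may over-oxidise, or the benzylic cation may lose a proton to give the benzylidene acid, which would erase a succinate stereocenter. The fallback sets out from 5 and comes back at 6. Radical benzylic bromination (NBS, light, PhCF3) would give (2R,3R)-2,3-bis[bromo(4-methoxyphenyl)methyl]butanedioic acid F3 (epimers at CHBr). NaHCO3 in aqueous acetone would then let each carboxylate displace the benzylic bromide of the other half, closing both lactones to 6; the CHBr configuration is immaterial because the aryl groups settle exo and these centers are ionised again in step 6.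

**Further compounds**

F1 | step 6 | (2R,3R)-2,3-bis(4-methoxybenzyl)-1,4-bis(2,4,6-trihydroxyphenyl)butane-1,4-dione | COc1ccc(C[C@@H](C(=O)c2c(O)cc(O)cc2O)[C@@H](Cc2ccc(OC)cc2)C(=O)c2c(O)cc(O)cc2O)cc1
F2 | step 7 | (E,2S,2'S)-5,5',7,7'-tetrahydroxy-2,2'-bis(4-methoxyphenyl)-[3,3'-bichromanylidene]-4,4'-dione | COc1ccc([C@@H]2Oc3cc(O)cc(O)c3C(=O)/C2=C2/C(=O)c3c(O)cc(O)cc3O[C@H]2c2ccc(OC)cc2)cc1
F3 | step 4 | (2R,3R)-2,3-bis[bromo(4-methoxyphenyl)methyl]butanedioic acid (epimers at CHBr) | COc1ccc(C(Br)[C@@H](C(=O)O)[C@@H](C(Br)c2ccc(OC)cc2)C(=O)O)cc1
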